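The rate constants were chosen freely; the rest is arithmetic.

If the substrate leaves a flask early, the question is how long the intermediate has had since then.

    substrate → intermediate (k1 = 0.0399 s⁻¹, Ea1 = 97.0 kJ mol⁻¹)
    intermediate → target (k2 = 0.0137 s⁻¹, Ea2 = 91.0 kJ mol⁻¹)
    substrate + target → side product (k3 = 121 M⁻¹ s⁻¹, Ea3 = 44.0 kJ mol⁻¹)
    2 substrate → self-condensation product (k4 = 8.50 M⁻¹ s⁻¹, Ea4 = 56.0 kJ mol⁻¹)
    (constants at 70 °C)

common to all: substrate 0.50 mM; time 2.0 min
- elm: at 55 °C until 1.0 min, from then on at 85 °C
- birch: temperature 85 °C
- cedar: temperature 55 °C
- larch: temperature 70 °C

- the flask that comes out highest in amount of target, in percent of the substrate charged, or "all alike" when all lie within 1.5 percentage points (elm / birch / cedar / larch / all alike)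
- target at the end, in percent of the substrate charged, elm
- target at the end, in percent of the substrate charged, birch
- target at the end, in percent of the substrate charged, cedar
- target at the end, in percent of the substrate charged, larch

- percentages count the substrate that a species holds: one side product or self-condensation product counts as two
- two of one species on the left: rate k times its square, two consumed each time
- at 70 °C the constants are as listed, elsewhere as the activation energies make them

The first question is which of the first two steps is slower in a hot flask. At 85 °C the first step runs at 9.94 min⁻¹ and the second at 3.13 min⁻¹. The substrate's half-life by the first step is 4.18 s. The quantity to carry is the intermediate's hot half-life by the second step, 13.3 s. The substrate's is shorter, so this reckoning takes the first step as over soon after heating and counts the time in intermediate half-lives.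

The next question is how many such half-lives fit. Birch has 9.02, and that count reckons a fraction 0.193 % of its intermediate as left. Elm has 4.51 after its change, which reckons 4.39 % as left. At their own temperatures, larch has 2.37 and cedar 0.552. Birch therefore has the highest count.

Can the losses overturn that order? The third and fourth steps lie 53.0 kJ mol⁻¹ and 41.0 kJ mol⁻¹ below the first in activation energy, so heat raises the first constant faster than either of theirs. Birch stands at 85 °C from the start, and this reckoning names birch without giving percentages.

The forecast also names birch. It gives 73 % for elm, 84 % for birch, 7.1 % for cedar and 52.7 % for larch, on the ground that “heat favours target over both bimolecular losses”.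

The simulation gives birch as highest, with 72.7 % for elm, 84.0 % for birch, 7.17 % for cedar and 52.3 % for larch.

In elm at 1.01 min, just after the change, the intermediate's half-life by the second step is 0.22 min, with about 1.00 min of heat ahead, and target is made 10.3 times faster than it is used up. At 2.00 min intermediate stands at 4.16 % in elm and 0.235 % in birch.

Elm read at 80 s lies 1.50 half-lives past the change. Elm's target gains 74.3 % of the charge from the change to 20.0 min, and that much, taken as intermediate at the change and decaying, gives 26.3 %. At that reading elm holds 32.5 % of intermediate, which is more, with substrate at 1.02 %.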